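**Retrosynthetic overview**
1. Target 18 ⇐ 17 by cleaving the two methyl ethers on ring B (the 2,6-dioxygenated, para-bridged ring; ring A is the meta-bridged monophenol ring).
2. 17 ⇐ 12: ring A and the 20-membered ring close together in an intramolecular cyclobutenone + aryl ynol ether benzannulation. The ynol ether oxygen becomes the diaryl ether oxygen and cyclobutenone C3 carries the C12 chain.
3. 12 ⇐ 6 + 7: Grignard addition to 3-ethoxycyclobutenone, with the dichlorovinyl ether as masked ynol ether.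
4. 6 ⇐ 3 + 4 (B-alkyl Suzuki–Miyaura coupling); 3 ⇐ 1 + 2.
5. Ring order: ring B is bought (in 1); ring A and the macrocycle form last and simultaneously (step 4).

Assumption: the target has no stereocentre and no configurationally stable planar chirality (the 20-membered ansa ring turns freely), so it is made as the single achiral compound drawn.

**Step 1**
Reactants: 1 4-bromo-2,6-dimethoxyphenol; 2 trichloroethylene
Product: 3 5-bromo-2-{[(E)-1,2-dichloroethenyl]oxy}-1,3-dimethoxybenzene
Conditions: K2CO3, DMF, 70 °C, 16 h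
Reagents that add atoms: none
Why: The phenoxide replaces one chloride of trichloroethylene by base-mediated vinylic addition–elimination (Greene-type dichlorovinyl ether synthesis), the trans addition fixing the E geometry, and the aryl bromide is inert to carbonate.

**Step 2**
Reactants: 3 5-bromo-2-{[(E)-1,2-dichloroethenyl]oxy}-1,3-dimethoxybenzene; 4 12-bromododec-1-ene
Product: 6 5-(12-bromododecyl)-2-{[(E)-1,2-dichloroethenyl]oxy}-1,3-dimethoxybenzene, via alkylborane 5 (not isolated)
Conditions: 4, 9-BBN, THF, 0 °C to rt; then 3, Pd(dppf)Cl2 (5 mol %), aq. K3PO4, THF/DMF, 50 °C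
Reagents that add atoms: none
Why: Anti-Markovnikov hydroboration followed by B-alkyl Suzuki–Miyaura coupling, in which zerovalent palladium with dppf inserts into the aryl C–Br bond faster than into the vinylic C–Cl bonds or the primary alkyl bromide, so the sp3–sp2 bond forms with both halide handles kept.

**Step 3**
Reactants: 6 5-(12-bromododecyl)-2-{[(E)-1,2-dichloroethenyl]oxy}-1,3-dimethoxybenzene; 7 3-ethoxycyclobut-2-en-1-one
Product: 12 3-{12-[4-(ethynyloxy)-3,5-dimethoxyphenyl]dodecyl}cyclobut-2-en-1-one, via Grignard reagent 8 (not isolated), via bromomagnesium cyclobutenolate 9 (not isolated), via lithium acetylide 10 (not isolated), via ethoxycyclobutenol 11 (not isolated)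
Conditions: Mg, THF, 35 °C; 7, −78 °C; n-BuLi (3 equiv), −78 to −40 °C; sat. aq. NH4Cl; then PPTS (5 mol %), wet THF, 0 °C, 15 min
Reagents that add atoms: water, O
Why: Magnesium inserts only into the primary C–Br bond (uncatalysed Grignard reagents leave 1,2-dichloroalkenes alone), 1,2-addition to the vinylogous ester 7 stores the enone as an alkoxide that survives the n-BuLi dehydrochlorination and chlorine–lithium exchange of the dichlorovinyl ether (Greene ynol ether synthesis), and mild acid then drives the Stork–Danheiser-type ionisation and hydrolysis of the 3-ethoxycyclobutenol to the cyclobutenone faster than hydration of the aryl ynol ether; the carbinol stereocentre of 9–11 is racemic and is destroyed in the transposition.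

**Step 4**
Reactants: 12 3-{12-[4-(ethynyloxy)-3,5-dimethoxyphenyl]dodecyl}cyclobut-2-en-1-one
Product: 17 ring B di-O-methyl ether of the target macrocycle (20-membered ring; ring A phenol free), via vinylketene 13 (not isolated), via fused vinylcyclobutenone 14 (not isolated), via dienylketene 15 (not isolated), via cyclohexadienone 16 (not isolated)
Conditions: PhMe, 1 mM (syringe-pump addition over 10 h), 80 °C, then 110 °C, 2 h
Reagents that add atoms: none
Why: Proposed new method: a macrocyclising intramolecular Danheiser benzannulation, in which thermal 4π opening of the cyclobutenone gives vinylketene 13, the tethered electron-rich aryl ynol ether traps it by [2+2] cycloaddition (ketene carbonyl carbon to the unsubstituted alkyne carbon) to give 14, and 4π opening to 15, 6π closure to 16 and tautomerisation give the 3-aryloxy-5-alkylphenol with regiochemistry fixed by the polarity of the two partners, while high dilution and the reversible formation of the vinylketene favour the 20-membered ring over oligomers; the closest known reaction is the intermolecular Danheiser benzannulation of 3-alkylcyclobutenones with alkoxyacetylenes to resorcinol monoethers, and no stereocentre remains in 17.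

**Step 5**
Reactants: 17 ring B di-O-methyl ether of the target macrocycle
Product: 18 CNP0314249.0 (target triol)
Conditions: BBr3 (5 equiv), CH2Cl2, −78 °C to rt; then H2O
Reagents that add atoms: none
Why: BBr3 demethylation of aryl methyl ethers proceeds by bromide attack on the O-methyl groups of the boron-complexed ethers while the diaryl ether and the alkyl chain are inert, giving the achiral triol.

**Compound list**
1 | 4-bromo-2,6-dimethoxyphenol | COc1cc(Br)cc(OC)c1O | starting material
2 | trichloroethylene | ClC=C(Cl)Cl | starting material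
3 | 5-bromo-2-{[(E)-1,2-dichloroethenyl]oxy}-1,3-dimethoxybenzene | COc1cc(Br)cc(OC)c1O/C(Cl)=C\Cl | intermediate
4 | 12-bromododec-1-ene | C=CCCCCCCCCCCBr | starting material
5 | 9-(12-bromododecyl)-9-borabicyclo[3.3.1]nonane | BrCCCCCCCCCCCCB1C2CCCC1CCC2 | intermediate (not isolated)
6 | 5-(12-bromododecyl)-2-{[(E)-1,2-dichloroethenyl]oxy}-1,3-dimethoxybenzene | COc1cc(CCCCCCCCCCCCBr)cc(OC)c1O/C(Cl)=C\Cl | intermediate
7 | 3-ethoxycyclobut-2-en-1-one | CCOC1=CC(=O)C1 | starting material
8 | [12-(4-{[(E)-1,2-dichloroethenyl]oxy}-3,5-dimethoxyphenyl)dodecyl]magnesium bromide | Br[Mg]CCCCCCCCCCCCc1cc(OC)c(O/C(Cl)=C\Cl)c(OC)c1 | intermediate (not isolated)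
9 | bromomagnesium 1-[12-(4-{[(E)-1,2-dichloroethenyl]oxy}-3,5-dimethoxyphenyl)dodecyl]-3-ethoxycyclobut-2-en-1-olate (racemic) | CCOC1=CC(CCCCCCCCCCCCc2cc(OC)c(O/C(Cl)=C\Cl)c(OC)c2)(O[Mg]Br)C1 | intermediate (not isolated)
10 | bromomagnesium 3-ethoxy-1-(12-{4-[(lithioethynyl)oxy]-3,5-dimethoxyphenyl}dodecyl)cyclobut-2-en-1-olate (racemic) | CCOC1=CC(CCCCCCCCCCCCc2cc(OC)c(OC#C[Li])c(OC)c2)(O[Mg]Br)C1 | intermediate (not isolated)
11 | 3-ethoxy-1-{12-[4-(ethynyloxy)-3,5-dimethoxyphenyl]dodecyl}cyclobut-2-en-1-ol (racemic) | CCOC1=CC(O)(CCCCCCCCCCCCc2cc(OC)c(OC#C)c(OC)c2)C1 | intermediate (not isolated)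
12 | 3-{12-[4-(ethynyloxy)-3,5-dimethoxyphenyl]dodecyl}cyclobut-2-en-1-one | COc1cc(CCCCCCCCCCCCC2=CC(=O)C2)cc(OC)c1OC#C | intermediate
13 | 15-[4-(ethynyloxy)-3,5-dimethoxyphenyl]-3-methylidenepentadec-1-en-1-one (vinylketene) | O=C=CC(=C)CCCCCCCCCCCCc1cc(OC)c(OC#C)c(OC)c1 | intermediate (not isolated)
14 | 4-alkenyl-3-aryloxycyclobut-2-enone fused to the 20-membered ring: ring B oxygen on C3, the 1-methylidene end of the chain on C4 (racemic) | O=C1C=C2Oc3c(OC)cc(CCCCCCCCCCCCC(=C)C12)cc3OC | intermediate (not isolated)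
15 | macrocyclic dienylketene: ketenylmethylidene on the ring carbon bearing the ring B oxygen, cis to the methylidene-bearing carbon | O=C=C/C1=C\C(=C)CCCCCCCCCCCCc2cc(OC)c(O1)c(OC)c2 | intermediate (not isolated)
16 | macrocyclic cyclohexa-2,4-dienone (keto tautomer of 17) | O=C1C=C2C=C(CCCCCCCCCCCCc3cc(OC)c(O2)c(OC)c3)C1 | intermediate (not isolated)
17 | ring B di-O-methyl ether of the target: 3-hydroxy ring A joined at C5 by a dodecane-1,12-diyl chain to C4 of ring B and at C3 by oxygen to C1 of ring B, which carries 2,6-dimethoxy groups | Oc1cc2cc(CCCCCCCCCCCCc3cc(OC)c(O2)c(OC)c3)c1 | intermediate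
18 | CNP0314249.0: as 17 with 2,6-dihydroxy groups on ring B (achiral) | Oc1cc2cc(c1)Oc1c(O)cc(cc1O)CCCCCCCCCCCC2 | target

**Totals**
Total steps: 5. Longest linear sequence: 5 steps (1 → 3 → 6 → 12 → 17 → 18).

**Three steps most likely to fail**

Step 4 (macrocyclising benzannulation). The risks are intermolecular ketene–ynol ether reaction giving oligomers and thermal loss of the terminal aryl ynol ether. The fallback builds ring A intermolecularly and closes the macrocycle by olefin metathesis; it sets out from 2 and 7 and comes back at 17. Purchased 4-allyl-2,6-dimethoxyphenol F1 is etherified with 2 (K2CO3, DMF, 70 °C) to 5-allyl-2-{[(E)-1,2-dichloroethenyl]oxy}-1,3-dimethoxybenzene F2. n-BuLi (2.3 equiv, THF, −78 to −40 °C) gives lithium (4-allyl-2,6-dimethoxyphenoxy)acetylide F3, which MeOH quenches to 5-allyl-2-(ethynyloxy)-1,3-dimethoxybenzene F4. Separately, purchased 11-bromoundec-1-ene F5 is converted with Mg in THF into undec-10-en-1-ylmagnesium bromide F6, which adds to 7 at −78 °C to give bromomagnesium 3-ethoxy-1-(undec-10-en-1-yl)cyclobut-2-en-1-olate F7; 1 M HCl at 0 °C then gives 3-(undec-10-en-1-yl)cyclobut-2-en-1-one F8. Intermolecular Danheiser benzannulation of F8 with F4 (1.5 equiv, PhMe, 0.4 M, 80 °C) gives 3-(4-allyl-2,6-dimethoxyphenoxy)-5-(undec-10-en-1-yl)phenol F9. Ring-closing metathesis (second-generation Grubbs catalyst RuCl2(=CHPh)(PCy3)(H2IMes), CH2Cl2, 2 mM, 40 °C) gives the chain-unsaturated macrocycle 2,3-didehydro-17 F10 (double bond between chain carbons 2 and 3 counted from ring B, E/Z mixture), and H2, Pd/C, EtOAc gives 17.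

Step 3 (one-pot cyclobutenone and ynol ether unveiling). The risks are attack of the Grignard reagent on the dichlorovinyl ether and acid hydration of the terminal ynol ether during the transposition. The fallback carries the alkyne as a bulky C-silyl ynol ether through stepwise operations; it sets out from 6 and comes back at 12. n-BuLi (2.3 equiv, THF, −78 °C; the primary bromide is inert to n-BuLi and to the acetylide at this temperature) converts 6 into lithium [4-(12-bromododecyl)-2,6-dimethoxyphenoxy]acetylide F11, which is silylated in the flask with iPr3SiOTf to {[4-(12-bromododecyl)-2,6-dimethoxyphenoxy]ethynyl}tri(propan-2-yl)silane F12. Mg in THF gives [12-(3,5-dimethoxy-4-{[tri(propan-2-yl)silylethynyl]oxy}phenyl)dodecyl]magnesium bromide F13, addition to 7 gives bromomagnesium 1-[12-(3,5-dimethoxy-4-{[tri(propan-2-yl)silylethynyl]oxy}phenyl)dodecyl]-3-ethoxycyclobut-2-en-1-olate F14, and 1 M HCl at 0 °C gives 3-[12-(3,5-dimethoxy-4-{[tri(propan-2-yl)silylethynyl]oxy}phenyl)dodecyl]cyclobut-2-en-1-one F15. The silylalkyne has no acidic hydrogen to quench the Grignard reagent and is shielded against hydration. Buffered Bu4NF/AcOH (THF, 0 °C) then removes silicon to give 12.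

Step 2 (B-alkyl Suzuki–Miyaura coupling). The risk is that palladium also engages the vinylic chlorides of the dichlorovinyl ether, which are competent cross-coupling sites, or the alkyl bromide. The fallback forms the aryl–chain link by cross-metathesis with no palladium; it sets out from 2 and comes back at 6. 4-Allyl-2,6-dimethoxyphenol F1 and 2 (K2CO3, DMF, 70 °C) give 5-allyl-2-{[(E)-1,2-dichloroethenyl]oxy}-1,3-dimethoxybenzene F2. Cross-metathesis with 11-bromoundec-1-ene F5 (3 equiv, second-generation Grubbs catalyst RuCl2(=CHPh)(PCy3)(H2IMes), CH2Cl2, 40 °C) gives 5-[(2E)-12-bromododec-2-en-1-yl]-2-{[(E)-1,2-dichloroethenyl]oxy}-1,3-dimethoxybenzene F16 (E/Z mixture). H2 with RhCl(PPh3)3 in benzene/EtOH saturates only the disubstituted alkene and gives 6.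

**Further compounds**
F1 | step 4 | 4-allyl-2,6-dimethoxyphenol (purchased) | C=CCc1cc(OC)c(O)c(OC)c1
F2 | step 4 | 5-allyl-2-{[(E)-1,2-dichloroethenyl]oxy}-1,3-dimethoxybenzene | C=CCc1cc(OC)c(O/C(Cl)=C\Cl)c(OC)c1
F3 | step 4 | lithium (4-allyl-2,6-dimethoxyphenoxy)acetylide | C=CCc1cc(OC)c(OC#C[Li])c(OC)c1
F4 | step 4 | 5-allyl-2-(ethynyloxy)-1,3-dimethoxybenzene | C=CCc1cc(OC)c(OC#C)c(OC)c1
F5 | step 4 | 11-bromoundec-1-ene (purchased) | C=CCCCCCCCCCBr
F6 | step 4 | undec-10-en-1-ylmagnesium bromide | C=CCCCCCCCCC[Mg]Br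
F7 | step 4 | bromomagnesium 3-ethoxy-1-(undec-10-en-1-yl)cyclobut-2-en-1-olate | CCOC1=CC(CCCCCCCCCC=C)(O[Mg]Br)C1
F8 | step 4 | 3-(undec-10-en-1-yl)cyclobut-2-en-1-one | C=CCCCCCCCCCC1=CC(=O)C1
F9 | step 4 | 3-(4-allyl-2,6-dimethoxyphenoxy)-5-(undec-10-en-1-yl)phenol | C=CCCCCCCCCCc1cc(O)cc(Oc2c(OC)cc(CC=C)cc2OC)c1
F10 | step 4 | 2,3-didehydro-17 (chain alkene between carbons 2 and 3 from ring B, E shown, E/Z mixture) | Oc1cc2cc(c1)CCCCCCCCC/C=C/Cc3cc(OC)c(O2)c(OC)c3
F11 | step 3 | lithium [4-(12-bromododecyl)-2,6-dimethoxyphenoxy]acetylide | BrCCCCCCCCCCCCc1cc(OC)c(OC#C[Li])c(OC)c1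
F12 | step 3 | {[4-(12-bromododecyl)-2,6-dimethoxyphenoxy]ethynyl}tri(propan-2-yl)silane | BrCCCCCCCCCCCCc1cc(OC)c(OC#C[Si](C(C)C)(C(C)C)C(C)C)c(OC)c1
F13 | step 3 | [12-(3,5-dimethoxy-4-{[tri(propan-2-yl)silylethynyl]oxy}phenyl)dodecyl]magnesium bromide | Br[Mg]CCCCCCCCCCCCc1cc(OC)c(OC#C[Si](C(C)C)(C(C)C)C(C)C)c(OC)c1
F14 | step 3 | bromomagnesium 1-[12-(3,5-dimethoxy-4-{[tri(propan-2-yl)silylethynyl]oxy}phenyl)dodecyl]-3-ethoxycyclobut-2-en-1-olate | CCOC1=CC(CCCCCCCCCCCCc2cc(OC)c(OC#C[Si](C(C)C)(C(C)C)C(C)C)c(OC)c2)(O[Mg]Br)C1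
F15 | step 3 | 3-[12-(3,5-dimethoxy-4-{[tri(propan-2-yl)silylethynyl]oxy}phenyl)dodecyl]cyclobut-2-en-1-one | COc1cc(CCCCCCCCCCCCC2=CC(=O)C2)cc(OC)c1OC#C[Si](C(C)C)(C(C)C)C(C)C
F16 | step 2 | 5-[(2E)-12-bromododec-2-en-1-yl]-2-{[(E)-1,2-dichloroethenyl]oxy}-1,3-dimethoxybenzene (E/Z mixture at the chain alkene) | BrCCCCCCCCC/C=C/Cc1cc(OC)c(O/C(Cl)=C\Cl)c(OC)c1
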